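**Strategy.** The route rests on disconnecting the ten-membered carbocycle at C7–C8 (germacrane numbering), closed last by an intramolecular Nozaki–Hiyama allylation. The step exploits the homoallylic alcohol unit C8(O)–C7–C11=C13: the C8 oxygen and the exocyclic methylene of the γ-lactone ring (O–C6–C7–C11–C12) are what a 3-(bromomethyl)butenolide leaves behind when its allylchromium adds through C7 to a C8 aldehyde. One operation should therefore close the carbocycle, set C7 and C8 and unveil the α-methylene lactone. The precursor is an open-chain butenolide bromide that already holds the C1–C10 oxirane (Sharpless epoxidation), the ring-cis C4=C5 alkene and a β,γ-epoxy aldehyde terminus.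

Key step: step 13

Remark on numbering: C8 bears the methacrylate, C9 is the ring CH2, C10 (bearing C14H2OAc) and C1 are the oxirane carbons, C2/C3 the CH2CH2 unit, C4 (bearing C15H2OH)=C5 the alkene, C6 the lactone O–CH, C7 the ring-fusion CH, C11=C13 the exo-methylene, C12 the lactone carbonyl.
Assumption: in step 8 the enantiomer of the ligand that delivers the (S)-carbinol at C6 is identified in a model coupling, and the route is written for it; compound 8 is taken as a catalogue compound.

Step 1
Reactants: 1 tert-butyldimethyl(prop-2-yn-1-yloxy)silane; 2 but-3-en-1-ylmagnesium bromide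
Product: 5 (E)-tert-butyl{[2-(iodomethylidene)hex-5-en-1-yl]oxy}dimethylsilane (iodine cis to the butenyl chain), via but-3-en-1-ylcopper 3 (not isolated), via alkenylcopper adduct 4 (not isolated)
Conditions: 2, CuBr·SMe2 (1 equiv), THF/Me2S, −45 °C; 1, −25 °C; I2, −45 → 0 °C
Reagents that add atoms: iodine, II
Why: Normant syn-carbocupration of a terminal alkyne: in THF the alkyl group should add to the internal carbon and copper to the terminus, and syn addition followed by iodinolysis with retention puts iodine cis to the butenyl chain, which fixes the ring-cis C4=C5 geometry (C3 cis to the future C6).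

Step 2
Reactants: 5
Product: 6 (E)-4-({[tert-butyl(dimethyl)silyl]oxy}methyl)-5-iodopent-4-enal
Conditions: OsO4 (2 mol %), NaIO4 (4 equiv), 2,6-lutidine, dioxane/H2O (3:1), rt
Reagents that add atoms: osmium tetroxide, O=[Os](=O)(=O)=O; sodium periodate, [Na+].[O-]I(=O)(=O)=O
Why: Lemieux–Johnson oxidation: the terminal monosubstituted alkene is dihydroxylated and cleaved far faster than the iodine-bearing trisubstituted alkene, so C1 is unveiled as the aldehyde without touching the vinyl iodide.

Step 3
Reactants: 7 methyl 2-[bis(2,2,2-trifluoroethoxy)phosphoryl]acetate; 8 1-[(2-bromoethoxy)methyl]-4-methoxybenzene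
Product: 9 methyl 2-[bis(2,2,2-trifluoroethoxy)phosphoryl]-4-[(4-methoxybenzyl)oxy]butanoate (racemic)
Conditions: NaH, DMSO, rt; 8, NaI (10 mol %), rt → 40 °C
Reagents that add atoms: none
Why: SN2 C-alkylation of the sodium phosphonoacetate by the primary bromide (in situ Finkelstein exchange); the new α-stereocentre is destroyed in step 4.

Step 4
Reactants: 6; 9
Product: 10 methyl (2Z,6E)-6-({[tert-butyl(dimethyl)silyl]oxy}methyl)-7-iodo-2-{2-[(4-methoxybenzyl)oxy]ethyl}hepta-2,6-dienoate
Conditions: 9, KHMDS, 18-crown-6, THF, −78 °C; then 6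
Reagents that add atoms: none
Why: Still–Gennari variant of the Horner–Wadsworth–Emmons olefination: fast, irreversible elimination from the kinetic adduct of the trifluoroethyl phosphonate should give the Z-enoate (ester carbon C14 cis to C2, C9 trans to C2), the geometry that becomes the trans oxirane.

Step 5
Reactants: 10
Product: 11 (2Z,6E)-6-({[tert-butyl(dimethyl)silyl]oxy}methyl)-7-iodo-2-{2-[(4-methoxybenzyl)oxy]ethyl}hepta-2,6-dien-1-ol
Conditions: DIBAL-H (2.5 equiv), CH2Cl2, −78 °C; Rochelle salt
Reagents that add atoms: none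
Why: 1,2-Reduction of the enoate to the allylic alcohol by DIBAL-H; vinyl iodide, PMB ether and silyl ether are inert at −78 °C and the alkene geometry is kept.

Step 6
Reactants: 11
Product: 12 [(2S,3R)-3-[(3E)-3-({[tert-butyl(dimethyl)silyl]oxy}methyl)-4-iodobut-3-en-1-yl]-2-{2-[(4-methoxybenzyl)oxy]ethyl}oxiran-2-yl]methanol
Conditions: Ti(OiPr)4 (0.3 equiv), L-(+)-diethyl tartrate (0.36 equiv), t-BuOOH, 4 Å MS, CH2Cl2, −20 °C
Reagents that add atoms: tert-butyl hydroperoxide, CC(C)(C)OO
Why: Sharpless asymmetric epoxidation: only the free C14 allylic alcohol binds titanium, so the C4=C5 alkene (a silyl ether) is untouched, L-(+)-tartrate should deliver oxygen to the face that gives C10 (S) and C1 (R), and the Z geometry is carried into the trans C9/C2 relation of the oxirane.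

Step 7
Reactants: 12
Product: 13 [(2S,3R)-3-[(3E)-3-({[tert-butyl(dimethyl)silyl]oxy}methyl)-4-iodobut-3-en-1-yl]-2-{2-[(4-methoxybenzyl)oxy]ethyl}oxiran-2-yl]methyl acetate
Conditions: Ac2O, Et3N, DMAP (cat.), CH2Cl2, 0 °C
Reagents that add atoms: acetic anhydride, CC(=O)OC(C)=O
Why: DMAP-catalysed O-acetylation of the primary epoxy alcohol installs the C14 acetate of the target and prevents later lactol formation with the C8 aldehyde; no stereocentre is involved.

Step 8
Reactants: 13; 14 (E)-but-2-enal
Product: 16 {(2S,3R)-3-[(3E,5S,6E)-3-({[tert-butyl(dimethyl)silyl]oxy}methyl)-5-hydroxyocta-3,6-dien-1-yl]-2-{2-[(4-methoxybenzyl)oxy]ethyl}oxiran-2-yl}methyl acetate, via alkenylchromium species 15 (not isolated)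
Conditions: CrCl2 (4 equiv), NiCl2 (2 mol %), N-[2-(4-isopropyl-4,5-dihydrooxazol-2-yl)-6-methylphenyl]methanesulfonamide (4.4 equiv; enantiomer chosen for the C6 configuration of 16), Et3N, THF, rt; 14 (3 equiv)
Reagents that add atoms: none
Why: Asymmetric Nozaki–Hiyama–Kishi coupling: nickel inserts into the C–I bond with retention, the alkenylchromium(III) adds 1,2 to the enal without touching oxirane, acetate or ethers, and the chiral sulfonamide–chromium complex should select the aldehyde face (reagent control) to set C6 as the (S)-carbinol.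

Step 9
Reactants: 16; 17 2-(bromomethyl)prop-2-enoic acid
Product: 18 2-(bromomethyl)prop-2-enoate ester of 16 at the C6 oxygen [(5S)-octa-3,6-dien-5-yl ester; other stereo as in 16]
Conditions: DCC, DMAP (5 mol %), CH2Cl2, 0 °C
Reagents that add atoms: none
Why: Steglich esterification of the secondary bis-allylic alcohol; low DMAP loading at 0 °C should avoid SN2′ attack on the allylic bromide, and C6 keeps its configuration because only the O–H bond reacts.

Step 10
Reactants: 18
Product: 19 {(2S,3R)-3-[(3E)-4-[(2R)-4-(bromomethyl)-5-oxo-2,5-dihydrofuran-2-yl]-3-({[tert-butyl(dimethyl)silyl]oxy}methyl)but-3-en-1-yl]-2-{2-[(4-methoxybenzyl)oxy]ethyl}oxiran-2-yl}methyl acetate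
Conditions: Grubbs second-generation catalyst (10 mol %), CH2Cl2 (5 mM), 40 °C
Reagents that add atoms: none
Why: Ring-closing metathesis: ruthenium should load on the disubstituted propenyl alkene (the trisubstituted C4=C5 and the acrylate are poor initiators), and five-membered closure onto the acrylate expels propene and closes the γ-lactone ring as the α-(bromomethyl)butenolide with C6 unchanged.

Step 11
Reactants: 19
Product: 20 {(2S,3R)-3-[(3E)-4-[(2R)-4-(bromomethyl)-5-oxo-2,5-dihydrofuran-2-yl]-3-({[tert-butyl(dimethyl)silyl]oxy}methyl)but-3-en-1-yl]-2-(2-hydroxyethyl)oxiran-2-yl}methyl acetate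
Conditions: DDQ (1.3 equiv), CH2Cl2/pH 7 buffer (10:1), 0 °C
Reagents that add atoms: none
Why: Oxidative cleavage of the PMB ether by DDQ under neutral buffered conditions, which the allylic bromide, oxirane, acetate and silyl ether should tolerate.

Step 12
Reactants: 20
Product: 21 {(2S,3R)-3-[(3E)-4-[(2R)-4-(bromomethyl)-5-oxo-2,5-dihydrofuran-2-yl]-3-({[tert-butyl(dimethyl)silyl]oxy}methyl)but-3-en-1-yl]-2-(2-oxoethyl)oxiran-2-yl}methyl acetate (used crude)
Conditions: Dess–Martin periodinane, NaHCO3, CH2Cl2, 0 °C → rt, 30 min; filtration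
Reagents that add atoms: none
Why: Dess–Martin oxidation of the primary alcohol under bicarbonate buffering, with no amine base that could open the β,γ-epoxy aldehyde by E1cB or attack the allylic bromide; the aldehyde is used at once.

Step 13
Reactants: 21
Product: 23 (1R,6R,7R,8S,10S)-14-acetoxy-15-(tert-butyldimethylsilyloxy)-1,10-epoxy-8-hydroxygermacra-4,11(13)-dien-12,6-olide (8α-OH; trans-lactone; ring-cis C4=C5), via allylchromium species 22 (not isolated)
Conditions: CrCl2 (8 equiv), degassed THF, rt; 21 added by syringe pump over 10 h (final 1 mM); then H2O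
Reagents that add atoms: none
Why: Two equivalents of Cr(II) reduce the allylic C13–Br bond to the allylchromium(III) species 22, which adds to the C8 aldehyde through C7 (SE2′) in a closed six-membered chair, so that one event forms C7–C8, the C8 carbinol and the exocyclic C11=C13 bond (Nozaki–Hiyama allylation). The closest known reactions are chromium-mediated macrocyclisations of aldehydes carrying a 2-(bromomethyl)acrylate unit to ten-membered germacranolide rings, and Barbier allylations of aldehydes by 3-(bromomethyl)furan-2(5H)-ones, which give β-(hydroxyalkyl)-α-methylene-γ-butyrolactones. The ten-membered carbocycle closes by 10-exo-trig attack of C7 on the C8 carbonyl, while the lactone and oxirane rings are already in place and the lactone only loses its endocyclic C7=C11 bond. C7 is controlled by C6: the aldehyde should be delivered to the butenolide face anti to the C6–C5 bond, because syn delivery would eclipse C5–C6–C7–C8 in the nascent ring, and this gives the trans-fused lactone (H-6β, H-7α). C8 is controlled by the allyl geometry, fixed as E-type by the butenolide ring (C6 trans to CH2Cr): the chair with C9 equatorial gives the anti adduct, i.e. the 8α-alcohol, with C6–C7–C8–C9 gauche as the ten-membered ring demands. The step needs cyclisation over oligomerisation and γ- over α-attack, secured by slow addition at about 1 mM and by the intrinsic SE2′ course of allylchromium reagents; Cr(II) should leave the oxirane, the esters, the silyl ether and the C4=C5 alkene untouched.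

Step 14
Reactants: 23
Product: 24 (1R,6R,7R,8S,10S)-14-acetoxy-15-(tert-butyldimethylsilyloxy)-1,10-epoxy-8-(methacryloyloxy)germacra-4,11(13)-dien-12,6-olide
Conditions: methacrylic anhydride (3 equiv), Et3N, DMAP, CH2Cl2, 0 °C → rt
Reagents that add atoms: methacrylic anhydride, C=C(C)C(=O)OC(=O)C(C)=C
Why: DMAP-catalysed O-acylation of the secondary C8 alcohol with retention at C8; the C15 silyl ether keeps the primary alcohol out of the reaction.

Step 15
Reactants: 24
Product: 25 target, (1R,6R,7R,8S,10S)-14-acetoxy-1,10-epoxy-15-hydroxy-8-(methacryloyloxy)germacra-4,11(13)-dien-12,6-olide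
Conditions: TBAF/AcOH (1:1), THF, 0 °C → rt
Reagents that add atoms: none
Why: Fluoride-induced desilylation of the primary allylic TBS ether; acetic acid buffering keeps the medium near neutral so that the esters, the α-methylene lactone and the acid- and base-sensitive epoxide should survive.

**Compound list**
1 | tert-butyldimethyl(prop-2-yn-1-yloxy)silane | C#CCO[Si](C)(C)C(C)(C)C | starting material
2 | but-3-en-1-ylmagnesium bromide | C=CCC[Mg]Br | starting material
3 | but-3-en-1-ylcopper(I) (MgBr2 complex) | C=CCC[Cu] | intermediate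
4 | (E)-[2-({[tert-butyl(dimethyl)silyl]oxy}methyl)hexa-1,5-dien-1-yl]copper (Cu cis to butenyl) | C=CCC/C(CO[Si](C)(C)C(C)(C)C)=C\[Cu] | intermediate
5 | (E)-tert-butyl{[2-(iodomethylidene)hex-5-en-1-yl]oxy}dimethylsilane | C=CCC/C(CO[Si](C)(C)C(C)(C)C)=C\I | intermediate
6 | (E)-4-({[tert-butyl(dimethyl)silyl]oxy}methyl)-5-iodopent-4-enal | O=CCC/C(CO[Si](C)(C)C(C)(C)C)=C\I | intermediate
7 | methyl 2-[bis(2,2,2-trifluoroethoxy)phosphoryl]acetate | COC(=O)CP(=O)(OCC(F)(F)F)OCC(F)(F)F | starting material
8 | 1-[(2-bromoethoxy)methyl]-4-methoxybenzene | COc1ccc(COCCBr)cc1 | starting material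
9 | methyl 2-[bis(2,2,2-trifluoroethoxy)phosphoryl]-4-[(4-methoxybenzyl)oxy]butanoate (racemic) | COC(=O)C(CCOCc1ccc(OC)cc1)P(=O)(OCC(F)(F)F)OCC(F)(F)F | intermediate
10 | methyl (2Z,6E)-6-(TBSO-methyl)-7-iodo-2-[2-(PMBO)ethyl]hepta-2,6-dienoate | COc1ccc(COCC/C(C(=O)OC)=C/CC/C(CO[Si](C)(C)C(C)(C)C)=C\I)cc1 | intermediate
11 | (2Z,6E)-6-(TBSO-methyl)-7-iodo-2-[2-(PMBO)ethyl]hepta-2,6-dien-1-ol | COc1ccc(COCC/C(CO)=C/CC/C(CO[Si](C)(C)C(C)(C)C)=C\I)cc1 | intermediate
12 | (2S,3R)-epoxy alcohol (oxirane C10/C1; C14H2OH on C10) | COc1ccc(COCC[C@@]2(CO)O[C@@H]2CC/C(CO[Si](C)(C)C(C)(C)C)=C\I)cc1 | intermediate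
13 | (2S,3R)-epoxy acetate | COc1ccc(COCC[C@@]2(COC(C)=O)O[C@@H]2CC/C(CO[Si](C)(C)C(C)(C)C)=C\I)cc1 | intermediate
14 | (E)-but-2-enal | C/C=C/C=O | starting material
15 | alkenylchromium(III) dichloride from 13 | COc1ccc(COCC[C@@]2(COC(C)=O)O[C@@H]2CC/C(CO[Si](C)(C)C(C)(C)C)=C\[Cr](Cl)Cl)cc1 | intermediate
16 | (5S)-bis-allylic alcohol (C6 carbinol; 3E,6E; oxirane 2S,3R) | COc1ccc(COCC[C@@]2(COC(C)=O)O[C@@H]2CC/C(CO[Si](C)(C)C(C)(C)C)=C\[C@@H](O)/C=C/C)cc1 | intermediate
17 | 2-(bromomethyl)prop-2-enoic acid | OC(=O)C(=C)CBr | starting material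
18 | 2-(bromomethyl)acrylate ester of 16 | COc1ccc(COCC[C@@]2(COC(C)=O)O[C@@H]2CC/C(CO[Si](C)(C)C(C)(C)C)=C\[C@@H](OC(=O)C(=C)CBr)/C=C/C)cc1 | intermediate
19 | (2R)-4-(bromomethyl)butenolide, PMB ether | COc1ccc(COCC[C@@]2(COC(C)=O)O[C@@H]2CC/C(CO[Si](C)(C)C(C)(C)C)=C\[C@H]3OC(=O)C(CBr)=C3)cc1 | intermediate
20 | (2R)-4-(bromomethyl)butenolide, C8 alcohol | OCC[C@@]1(COC(C)=O)O[C@@H]1CC/C(CO[Si](C)(C)C(C)(C)C)=C\[C@H]2OC(=O)C(CBr)=C2 | intermediate
21 | (2R)-4-(bromomethyl)butenolide, C8 aldehyde | O=CC[C@@]1(COC(C)=O)O[C@@H]1CC/C(CO[Si](C)(C)C(C)(C)C)=C\[C@H]2OC(=O)C(CBr)=C2 | intermediate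
22 | allylchromium(III) dichloride from 21 | O=CC[C@@]1(COC(C)=O)O[C@@H]1CC/C(CO[Si](C)(C)C(C)(C)C)=C\[C@H]2OC(=O)C(C[Cr](Cl)Cl)=C2 | intermediate
23 | (1R,6R,7R,8S,10S)-14-acetoxy-15-(TBSO)-1,10-epoxy-8-hydroxygermacra-4,11(13)-dien-12,6-olide | O[C@H]1C[C@@]2(COC(C)=O)O[C@@H]2CC/C(CO[Si](C)(C)C(C)(C)C)=C\[C@H]2OC(=O)C(=C)[C@H]12 | intermediate
24 | 8-O-methacryloyl derivative of 23 | C=C(C)C(=O)O[C@H]1C[C@@]2(COC(C)=O)O[C@@H]2CC/C(CO[Si](C)(C)C(C)(C)C)=C\[C@H]2OC(=O)C(=C)[C@H]12 | intermediate
25 | CNP0306006.2 | C=C(C)C(=O)O[C@H]1C[C@@]2(COC(C)=O)O[C@@H]2CC/C(CO)=C\[C@H]2OC(=O)C(=C)[C@H]12 | target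

**Step count.** Total: 15 steps. Longest linear sequence: 14 steps (1, 2, 4–15); step 3 is a one-step side branch.

**Steps most likely to fail**

Step 13. What may go wrong: oligomerisation, or loss of the β,γ-epoxy aldehyde to the Lewis-acidic Cr(III) salts before the slow ring closure, or erosion of the C7/C8 selectivity. The fallback replaces the reductive Barbier process by a neutral intramolecular allylboration. It sets out from 19: palladium-catalysed Miyaura-type borylation of the allylic bromide (B2pin2, Pd2(dba)3, toluene, 50 °C) should give the 4-[(pinacolboryl)methyl]butenolide F1. DDQ then frees the C8 alcohol of the allylboronate F2, and buffered Dess–Martin oxidation gives the boronate aldehyde F3. At high dilution in toluene (25–60 °C) F3 should cyclise through the closed boron chair (γ-attack at C7, same E-type geometry, anti adduct). Triethanolamine work-up then gives 23, where the route is rejoined.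

Step 8. What may go wrong: poor facial selectivity of the alkenylchromium addition to the small enal, with no help from the remote oxirane and C6 epimers that are hard to separate. The fallback sets C6 by ketone reduction. From 13, the ligand-free Ni/Cr coupling with 14 gives 16 together with its C6 epimer F4. MnO2 oxidises the mixture to the cross-conjugated dienone F5. Corey–Bakshi–Shibata reduction ((R)-Me-CBS, catecholborane, toluene, −78 °C; the β,β-disubstituted alkenyl arm acting as the large group) should return 16.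

Step 1. What may go wrong: wrong regiochemistry of the copper addition (copper on the internal carbon, then β-elimination of silanolate to an allene). The fallback uses hydroxyl-directed anti-carbomagnesiation followed by ipso-iododesilylation. It sets out from 2 and commercial 3-(trimethylsilyl)prop-2-yn-1-ol (C[Si](C)(C)C#CCO). CuI-catalysed addition in THF should place the butenyl group on the carbinol-bearing alkyne carbon and the alkoxide-chelated magnesium on the silyl-bearing carbon; protonation gives the (E)-silyl allylic alcohol F6, in which silicon is cis to the butenyl chain. TBSCl/imidazole gives the silyl ether F7. N-Iodosuccinimide (MeCN/ClCH2CN, 0 °C) should replace silicon by iodine with retention, giving 5.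

**Further compounds**
F1 | step 13 | 4-[(pinacolboryl)methyl]butenolide, PMB ether (Bpin in place of Br in 19) | COc1ccc(COCC[C@@]2(COC(C)=O)O[C@@H]2CC/C(CO[Si](C)(C)C(C)(C)C)=C\[C@H]3OC(=O)C(CB4OC(C)(C)C(C)(C)O4)=C3)cc1
F2 | step 13 | allylboronate C8 alcohol | OCC[C@@]1(COC(C)=O)O[C@@H]1CC/C(CO[Si](C)(C)C(C)(C)C)=C\[C@H]2OC(=O)C(CB3OC(C)(C)C(C)(C)O3)=C2
F3 | step 13 | allylboronate C8 aldehyde | O=CC[C@@]1(COC(C)=O)O[C@@H]1CC/C(CO[Si](C)(C)C(C)(C)C)=C\[C@H]2OC(=O)C(CB3OC(C)(C)C(C)(C)O3)=C2
F4 | step 8 | C6 epimer of 16 [(5R)-carbinol] | COc1ccc(COCC[C@@]2(COC(C)=O)O[C@@H]2CC/C(CO[Si](C)(C)C(C)(C)C)=C\[C@H](O)/C=C/C)cc1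
F5 | step 8 | cross-conjugated dienone (C6 ketone) | COc1ccc(COCC[C@@]2(COC(C)=O)O[C@@H]2CC/C(CO[Si](C)(C)C(C)(C)C)=C\C(=O)/C=C/C)cc1
F6 | step 1 | (E)-2-(but-3-en-1-yl)-3-(trimethylsilyl)prop-2-en-1-ol | C=CCC/C(CO)=C\[Si](C)(C)C
F7 | step 1 | TBS ether of F6 | C=CCC/C(CO[Si](C)(C)C(C)(C)C)=C\[Si](C)(C)C
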